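**Retrosynthetic overview**
- The target is a cis-fused (1(10)Z,4E)-germacra-1(10),4-dien-12,6-olide; the last disconnections are the C9 silyl ether and the C3 (R)-2-methylbutanoate.
- Enabling feature: in the ten-membered ring, C10=C1–C2–C3–C4=C5 is a cyclodeca-1,5-diene with C2–C3 as its central σ-bond. A retro-Cope step maps it onto a cis-1,2-dialkenylcyclohexane (ring A, C5–C10, bond C5–C10 restored). C5 can carry a transient oxygen (alkoxide → enolate → enol triflate → H), and the C3 oxygen becomes the terminus of a (Z)-enol ether.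
- Forward, an anionic oxy-Cope ring expansion forms C2–C3, turns ring A into the ten-membered ring, sets both ring alkene geometries and sets C3.
- Ring A comes from (R)-carvone: vinyl addition, directed epoxidation and a semipinacol 1,2-vinyl shift give C9–O and the C10 quaternary centre; the isopropenyl group becomes the cis-fused lactone (ring B) with C11 set by conjugate reduction.
- Ring order: ring A (chiral pool) → ring B (γ-lactone) → ten-membered ring by four-carbon expansion of ring A.

Key step: step 13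

Remark on numbering: germacranolide numbers are used (ring C1–C10, C1=C10 and C4=C5, ester on C3, OH on C9, lactone O on C6, C7–C11(C13)–C12(=O), C14 on C10, C15 on C4); "up/down" refer to ring A drawn with the lactone oxygen down.
Assumption: (2R)-2-methylbutanoic acid 29 is taken as a purchasable compound.

**Step 1**
Reactants: 1 (R)-carvone; 2 vinylmagnesium bromide
Product: 3 (1S,5R)-1-ethenyl-2-methyl-5-(prop-1-en-2-yl)cyclohex-2-en-1-ol
Conditions: THF, −78 → 0 °C; then H2O
Reagents that add atoms: none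
Why: Grignard 1,2-addition to the enone; axial attack anti to the pseudo-equatorial isopropenyl group should place vinyl trans and the new tertiary OH cis to the C7 substituent.

**Step 2**
Reactants: 3 dienol
Product: 4 (1S,2S,4R,6S)-2-ethenyl-1-methyl-4-(prop-1-en-2-yl)-7-oxabicyclo[4.1.0]heptan-2-ol
Conditions: VO(acac)2 (2 mol %), t-BuOOH, CH2Cl2, 0 °C → rt
Reagents that add atoms: tert-butyl hydroperoxide, CC(C)(C)OO
Why: Vanadium-catalysed hydroxyl-directed epoxidation (Sharpless–Michaelson type) should deliver oxygen to the trisubstituted ring alkene syn to the tertiary OH and leave the vinyl and isopropenyl groups untouched.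

**Step 3**
Reactants: 4 epoxy alcohol
Product: 5 (2R,3S,5R)-2-ethenyl-3-hydroxy-2-methyl-5-(prop-1-en-2-yl)cyclohexan-1-one
Conditions: BF3·OEt2 (0.2 equiv), CH2Cl2, −78 → −40 °C
Reagents that add atoms: none
Why: Semipinacol rearrangement of a 2,3-epoxy alcohol: the vinyl group, anti-periplanar to the breaking tertiary C10–O bond, shifts suprafacially from C5 to C10 with inversion at C10, which should give the C5 ketone, the C10 quaternary centre (vinyl trans to O9) and the C9 alcohol with retention.

**Step 4**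
Reactants: 5 hydroxy ketone
Product: 6 (2R,3S,5R)-3-[(tert-butyldimethylsilyl)oxy]-2-ethenyl-2-methyl-5-(prop-1-en-2-yl)cyclohexan-1-one
Conditions: TBSOTf, 2,6-lutidine, CH2Cl2, −78 → 0 °C
Reagents that add atoms: tert-butyldimethylsilyl trifluoromethanesulfonate, CC(C)(C)[Si](C)(C)OS(=O)(=O)C(F)(F)F
Why: Silylation of the hindered secondary alcohol under non-basic conditions protects C9–OH and avoids retro-aldol cleavage of the β-hydroxy ketone.

**Step 5**
Reactants: 6 silyl ether
Product: 7 (2R,3S,5R)-3-[(tert-butyldimethylsilyl)oxy]-2-ethenyl-5-(3-hydroxyprop-1-en-2-yl)-2-methylcyclohexan-1-one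
Conditions: SeO2 (0.3 equiv), t-BuOOH, salicylic acid (cat.), CH2Cl2, rt
Reagents that add atoms: tert-butyl hydroperoxide, CC(C)(C)OO
Why: Catalytic SeO2 allylic oxidation (ene reaction, then [2,3] shift) should oxidise the methyl group of the 1,1-disubstituted alkene; the vinyl group on C10 has no allylic hydrogen.

**Step 6**
Reactants: 7 allylic alcohol
Product: 8 2-[(1R,3S,4R)-3-[(tert-butyldimethylsilyl)oxy]-4-ethenyl-4-methyl-5-oxocyclohexyl]prop-2-enal
Conditions: MnO2, CH2Cl2, rt
Reagents that add atoms: none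
Why: MnO2 oxidation is selective for the primary allylic alcohol and stops at the enal.

**Step 7**
Reactants: 8 enal
Product: 9 2-[(1R,3S,4R)-3-[(tert-butyldimethylsilyl)oxy]-4-ethenyl-4-methyl-5-oxocyclohexyl]prop-2-enoic acid
Conditions: NaClO2, NaH2PO4, 2-methylbut-2-ene, t-BuOH/H2O, 0 °C → rt
Reagents that add atoms: sodium chlorite, [Na+].[O-]Cl=O
Why: Pinnick oxidation converts the enal to the acrylic acid while the scavenger protects the alkenes from HOCl.

**Step 8**
Reactants: 9 keto acid
Product: 12 cis-fused α-methylene keto lactone, via dilithium enolate carboxylate 10 (not isolated), via α-iodo ketone carboxylate 11 (not isolated)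
Conditions: LiN(SiMe3)2 (2.2 equiv), THF, −78 °C; I2 (1.1 equiv), −78 °C → rt
Reagents that add atoms: none
Why: Enolate α-iodination at C6 (the only enolisable position) anti to the C7 side chain, then intramolecular 5-exo-tet displacement of iodide by the carboxylate with inversion, should give the cis-fused γ-lactone with O6 cis to C7–C11; a cis-iodide would equilibrate by iodide exchange.

**Step 9**
Reactants: 12 α-methylene lactone
Product: 14 (3R,3aS,5S,6R,7aR)-keto lactone with C11 methyl, via copper enolate 13 (not isolated)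
Conditions: [(Ph3P)CuH]6 (0.2 equiv of hexamer), toluene, rt; then H2O
Reagents that add atoms: none
Why: Copper hydride conjugate reduction (Stryker type) of the exocyclic enoate spares the ketone and vinyl group, and kinetic protonation of the enolate on the convex face of the cis-fused bicycle should put H11 cis to H7, i.e. (11R).

**Step 10**
Reactants: 15 propyne; 16 pinacol
Product: 18 2-[(Z)-2-bromoprop-1-en-1-yl]-4,4,5,5-tetramethyl-1,3,2-dioxaborolane, via dibromoborane 17 (not isolated)
Conditions: BBr3, CH2Cl2, −78 °C; then pinacol, −78 °C → rt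
Reagents that add atoms: boron tribromide, BrB(Br)Br
Why: syn-Bromoboration of propyne (Br to the internal carbon, B to the terminus) fixes Br and B cis, and immediate esterification with pinacol prevents geometric isomerisation.

**Step 11**
Reactants: 18 alkenyl boronate; 19 (4-methoxyphenyl)methanol
Product: 20 1-({[(Z)-2-bromoprop-1-en-1-yl]oxy}methyl)-4-methoxybenzene
Conditions: Cu(OAc)2 (2 equiv), Et3N, 4 Å MS, CH2Cl2, rt, air
Reagents that add atoms: none
Why: Copper-mediated oxidative C–O coupling of an alkenyl boronate with an alcohol (Chan–Evans–Lam type) proceeds with retention of alkene geometry, so Br and O stay cis.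

**Step 12**
Reactants: 20 bromo enol ether; 14 keto lactone
Product: 23 tertiary alcohol (3R,3aS,5S,6R,7S,7aR) carrying the (Z)-enol ether on C5, via alkenyllithium 21 (not isolated), via alkenylcerium dichloride 22 (not isolated)
Conditions: t-BuLi (2.0 equiv), Et2O, −78 °C; CeCl3, THF, −78 °C; then 14, −78 °C; then H2O
Reagents that add atoms: none
Why: Br–Li exchange with retention, transmetalation and organocerium carbonyl addition (Imamoto type); attack should be axial, anti to the axial C10 methyl and the axial lactone oxygen on C6, placing the C5 alkenyl group cis to the C10 vinyl group, while the oxophilic, weakly basic cerium reagent should spare the lactone and not enolise C6.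

**Step 13 (key step)**
Reactants: 23 tertiary alcohol
Product: 26 ring-expanded enol triflate, via potassium alkoxide 24 (not isolated), via potassium enolate 25 (not isolated)
Conditions: KN(SiMe3)2 (1.05 equiv), THF, −78 °C → rt; then Comins' reagent, −78 → 0 °C
Reagents that add atoms: N-(5-chloropyridin-2-yl)-1,1,1-trifluoro-N-[(trifluoromethyl)sulfonyl]methanesulfonamide (Comins' reagent), FC(F)(F)S(=O)(=O)N(c1ccc(Cl)cn1)S(=O)(=O)C(F)(F)F
Why: Deprotonation gives alkoxide 24, whose C3=C4–C5–C10–C1=C2 1,5-diene undergoes an anionic oxy-Cope [3,3] shift (C5–C10 breaks, C2–C3 forms) to the regiodefined enolate 25, which is O-triflated; the closest known reaction type is the anionic oxy-Cope ring expansion of cis-1,2-dialkenylcyclohexanols to cyclodec-5-enones with enolate trapping. The ten-membered ring is not closed by a cyclisation but by a four-carbon ring expansion of ring A through a chair-like six-centre transition state. Only the ring A chair with C7–C11 and the C9 silyloxy group equatorial is populated; in it the C5 alkenyl group is axial and the C10 vinyl group equatorial, so C6 sits pseudo-equatorial and C9 pseudo-axial in the Cope chair, which should give the 4E enolate double bond and the 1(10)Z double bond. C3 is set by chirality transfer from C5 and C10 through this chair: the (Z)-enol ether places the benzyloxy oxygen pseudo-axial, so C2 bonds to the face of C3 that gives (3S). The step needs chair over boat and [3,3] shift over fragmentation or lactone enolisation; the ring A substituents secure the chair, only 1.05 equiv of base is used, and a potassium ion bridging O5 and the pseudo-axial benzyloxy oxygen should offset their 1,3-diaxial contact. The triflate stores the C4=C5 geometry for replacement of O by H in step 14.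

**Step 14**
Reactants: 26 enol triflate
Product: 27 (3R,3aS,5S,6Z,9S,10E,11aR)-5-silyloxy-9-(4-methoxybenzyloxy) germacradienolide
Conditions: Pd(OAc)2 (5 mol %), PPh3 (10 mol %), HCO2H, n-Bu3N, DMF, 50 °C
Reagents that add atoms: none
Why: Pd-catalysed formate reduction of an enol triflate (Cacchi type): oxidative addition to zerovalent palladium, decarboxylation of formate and C–H reductive elimination replace OTf by H with retention, which should give the 4E alkene.

**Step 15**
Reactants: 27 PMB ether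
Product: 28 (3R,3aS,5S,6Z,9S,10E,11aR)-5-silyloxy-9-hydroxy germacradienolide
Conditions: DDQ, CH2Cl2/pH 7 buffer, 0 °C
Reagents that add atoms: none
Why: Oxidative cleavage of the 4-methoxybenzyl ether by DDQ frees C3–OH without acid, leaving the silyl ether, lactone and ring alkenes intact.

**Step 16**
Reactants: 29 (2R)-2-methylbutanoic acid; 28 allylic alcohol
Product: 31 silyl-protected target ester, via mixed anhydride 30 (not isolated)
Conditions: 2,4,6-trichlorobenzoyl chloride, Et3N, toluene, rt; then 28, DMAP, rt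
Reagents that add atoms: none
Why: Yamaguchi esterification acylates the hindered secondary allylic alcohol with retention at C3 and without ketene formation, so the (2R) acid centre should be preserved.

**Step 17**
Reactants: 31 silyl ether
Product: 32 target
Conditions: HF·pyridine, pyridine/THF, 0 °C → rt
Reagents that add atoms: none
Why: Buffered fluoride desilylation frees C9–OH without acid-induced transannular cyclisation or ester migration.

**Compound list**
1 | (R)-carvone, (5R)-2-methyl-5-(prop-1-en-2-yl)cyclohex-2-en-1-one | CC1=CC[C@@H](C(C)=C)CC1=O | starting material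
2 | vinylmagnesium bromide | C=C[Mg]Br | starting material
3 | (1S,5R)-1-ethenyl-2-methyl-5-(prop-1-en-2-yl)cyclohex-2-en-1-ol | C=C[C@]1(O)C(C)=CC[C@@H](C(C)=C)C1 | intermediate
4 | (1S,2S,4R,6S)-2-ethenyl-1-methyl-4-(prop-1-en-2-yl)-7-oxabicyclo[4.1.0]heptan-2-ol | C=C[C@]1(O)[C@@]2(C)O[C@H]2C[C@@H](C(C)=C)C1 | intermediate
5 | (2R,3S,5R)-2-ethenyl-3-hydroxy-2-methyl-5-(prop-1-en-2-yl)cyclohexan-1-one | C=C[C@]1(C)[C@@H](O)C[C@@H](C(C)=C)CC1=O | intermediate
6 | (2R,3S,5R)-3-[(tert-butyldimethylsilyl)oxy]-2-ethenyl-2-methyl-5-(prop-1-en-2-yl)cyclohexan-1-one | C=C[C@]1(C)[C@@H](O[Si](C)(C)C(C)(C)C)C[C@@H](C(C)=C)CC1=O | intermediate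
7 | (2R,3S,5R)-3-[(tert-butyldimethylsilyl)oxy]-2-ethenyl-5-(3-hydroxyprop-1-en-2-yl)-2-methylcyclohexan-1-one | C=C[C@]1(C)[C@@H](O[Si](C)(C)C(C)(C)C)C[C@@H](C(=C)CO)CC1=O | intermediate
8 | 2-[(1R,3S,4R)-3-[(tert-butyldimethylsilyl)oxy]-4-ethenyl-4-methyl-5-oxocyclohexyl]prop-2-enal | C=C[C@]1(C)[C@@H](O[Si](C)(C)C(C)(C)C)C[C@@H](C(=C)C=O)CC1=O | intermediate
9 | 2-[(1R,3S,4R)-3-[(tert-butyldimethylsilyl)oxy]-4-ethenyl-4-methyl-5-oxocyclohexyl]prop-2-enoic acid | C=C[C@]1(C)[C@@H](O[Si](C)(C)C(C)(C)C)C[C@@H](C(=C)C(=O)O)CC1=O | intermediate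
10 | dilithium enolate carboxylate of 9 (enolate C5=C6) | C=C[C@]1(C)[C@@H](O[Si](C)(C)C(C)(C)C)C[C@@H](C(=C)C(=O)[O-])C=C1[O-].[Li+].[Li+] | intermediate
11 | lithium carboxylate of the C6-iodo ketone (iodine trans to the acrylate side chain) | C=C[C@]1(C)[C@@H](O[Si](C)(C)C(C)(C)C)C[C@@H](C(=C)C(=O)[O-])[C@H](I)C1=O.[Li+] | intermediate
12 | (3aS,5S,6R,7aR)-5-[(tert-butyldimethylsilyl)oxy]-6-ethenyl-6-methyl-3-methylidenehexahydro-1-benzofuran-2,7-dione | C=C[C@]1(C)[C@@H](O[Si](C)(C)C(C)(C)C)C[C@H]2C(=C)C(=O)O[C@H]2C1=O | intermediate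
13 | copper enolate of 14 (triphenylphosphine-ligated, O-bound) | C=C[C@]1(C)[C@@H](O[Si](C)(C)C(C)(C)C)C[C@H]2C(C)=C(O[Cu])O[C@H]2C1=O | intermediate
14 | (3R,3aS,5S,6R,7aR)-5-[(tert-butyldimethylsilyl)oxy]-6-ethenyl-3,6-dimethylhexahydro-1-benzofuran-2,7-dione | C=C[C@]1(C)[C@@H](O[Si](C)(C)C(C)(C)C)C[C@H]2[C@@H](C)C(=O)O[C@H]2C1=O | intermediate
15 | propyne | CC#C | starting material
16 | pinacol, 2,3-dimethylbutane-2,3-diol | CC(C)(O)C(C)(C)O | starting material
17 | (Z)-(2-bromoprop-1-en-1-yl)dibromoborane | C/C(Br)=C/B(Br)Br | intermediate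
18 | 2-[(Z)-2-bromoprop-1-en-1-yl]-4,4,5,5-tetramethyl-1,3,2-dioxaborolane | C/C(Br)=C/B1OC(C)(C)C(C)(C)O1 | intermediate
19 | (4-methoxyphenyl)methanol | COc1ccc(CO)cc1 | starting material
20 | 1-({[(Z)-2-bromoprop-1-en-1-yl]oxy}methyl)-4-methoxybenzene | C/C(Br)=C/OCc1ccc(OC)cc1 | intermediate
21 | {1-[(4-methoxybenzyl)oxy]prop-1-en-2-yl}lithium, Li cis to O | C/C([Li])=C/OCc1ccc(OC)cc1 | intermediate
22 | dichloro{1-[(4-methoxybenzyl)oxy]prop-1-en-2-yl}cerium, Ce cis to O | C/C([Ce](Cl)Cl)=C/OCc1ccc(OC)cc1 | intermediate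
23 | (3R,3aS,5S,6R,7S,7aR)-5-[(tert-butyldimethylsilyl)oxy]-6-ethenyl-7-hydroxy-7-{(1Z)-1-[(4-methoxyphenyl)methoxy]prop-1-en-2-yl}-3,6-dimethylhexahydro-1-benzofuran-2(3H)-one | C=C[C@]1(C)[C@@H](O[Si](C)(C)C(C)(C)C)C[C@H]2[C@@H](C)C(=O)O[C@H]2[C@]1(O)/C(C)=C\OCc1ccc(OC)cc1 | intermediate
24 | potassium alkoxide of 23 | C=C[C@]1(C)[C@@H](O[Si](C)(C)C(C)(C)C)C[C@H]2[C@@H](C)C(=O)O[C@H]2[C@]1([O-])/C(C)=C\OCc1ccc(OC)cc1.[K+] | intermediate
25 | potassium (3R,3aS,5S,6Z,9S,10Z,11aR)-5-[(tert-butyldimethylsilyl)oxy]-9-[(4-methoxyphenyl)methoxy]-3,6,10-trimethyl-2-oxo-2,3,3a,4,5,8,9,11a-octahydrocyclodeca[b]furan-11-olate | COc1ccc(CO[C@H]2C/C=C(/C)[C@@H](O[Si](C)(C)C(C)(C)C)C[C@@H]3[C@H](/C([O-])=C/2C)OC(=O)[C@@H]3C)cc1.[K+] | intermediate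
26 | (3R,3aS,5S,6Z,9S,10Z,11aR)-5-[(tert-butyldimethylsilyl)oxy]-9-[(4-methoxyphenyl)methoxy]-3,6,10-trimethyl-2-oxo-2,3,3a,4,5,8,9,11a-octahydrocyclodeca[b]furan-11-yl trifluoromethanesulfonate | COc1ccc(CO[C@H]2C/C=C(/C)[C@@H](O[Si](C)(C)C(C)(C)C)C[C@@H]3[C@H](/C(OS(=O)(=O)C(F)(F)F)=C/2C)OC(=O)[C@@H]3C)cc1 | intermediate
27 | (3R,3aS,5S,6Z,9S,10E,11aR)-5-[(tert-butyldimethylsilyl)oxy]-9-[(4-methoxyphenyl)methoxy]-3,6,10-trimethyl-3a,4,5,8,9,11a-hexahydrocyclodeca[b]furan-2(3H)-one | COc1ccc(CO[C@H]2C/C=C(/C)[C@@H](O[Si](C)(C)C(C)(C)C)C[C@@H]3[C@H](/C=C/2C)OC(=O)[C@@H]3C)cc1 | intermediate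
28 | (3R,3aS,5S,6Z,9S,10E,11aR)-5-[(tert-butyldimethylsilyl)oxy]-9-hydroxy-3,6,10-trimethyl-3a,4,5,8,9,11a-hexahydrocyclodeca[b]furan-2(3H)-one | O[C@H]1C/C=C(/C)[C@@H](O[Si](C)(C)C(C)(C)C)C[C@@H]2[C@H](/C=C/1C)OC(=O)[C@@H]2C | intermediate
29 | (2R)-2-methylbutanoic acid | CC[C@@H](C)C(=O)O | starting material
30 | (2R)-2-methylbutanoic 2,4,6-trichlorobenzoic anhydride | CC[C@@H](C)C(=O)OC(=O)c1c(Cl)cc(Cl)cc1Cl | intermediate
31 | (3R,3aS,5S,6Z,9S,10E,11aR)-5-[(tert-butyldimethylsilyl)oxy]-3,6,10-trimethyl-2-oxo-2,3,3a,4,5,8,9,11a-octahydrocyclodeca[b]furan-9-yl (2R)-2-methylbutanoate | CC[C@@H](C)C(=O)O[C@H]1C/C=C(/C)[C@@H](O[Si](C)(C)C(C)(C)C)C[C@@H]2[C@H](/C=C/1C)OC(=O)[C@@H]2C | intermediate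
32 | (3R,3aS,5S,6Z,9S,10E,11aR)-5-hydroxy-3,6,10-trimethyl-2-oxo-2,3,3a,4,5,8,9,11a-octahydrocyclodeca[b]furan-9-yl (2R)-2-methylbutanoate | CC[C@@H](C)C(=O)O[C@H]1C/C=C(/C)[C@@H](O)C[C@@H]2[C@H](/C=C/1C)OC(=O)[C@@H]2C | target

**Step count and risks**
Total steps: 17. Longest linear sequence: 15 (steps 1–9 and 12–17); steps 10–11 make the side fragment that joins in step 12.

Steps most likely to fail:

1. Step 13. The tertiary alkoxide may enolise the lactone α-position (loss of the C11 configuration), or fragment before the [3,3] shift, which is slowed by the pseudo-axial alkoxy group. The fallback is a neutral thermal siloxy-Cope route that sets out from 23. Silylation with 1-(trimethylsilyl)imidazole (neat, 60 °C) should give the tertiary trimethylsilyl ether F1. Heating F1 in o-dichlorobenzene at about 200 °C in a base-washed sealed tube should give, through the same ring-enforced chair, the ring-expanded trimethylsilyl enol ether F2. Fluoride-induced triflation of F2 (CsF, Comins' reagent, DME, rt) returns the route at 26.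

2. Step 12. The organometallic may attack the lactone carbonyl, the α-acyloxy ketone may enolise, or the β-alkoxyalkenyl metal may be lost by β-elimination before it adds. The fallback builds the C5 side chain from a small acetylide and sets out from 19 and 14. Treating 19 with KH and trichloroethylene (THF) should give the (E)-1,2-dichlorovinyl ether F3. n-BuLi (2.2 equiv, −78 °C) converts F3 by elimination and Cl–Li exchange into lithium [(4-methoxybenzyl)oxy]acetylide F4, a small, ketone-selective nucleophile. Axial addition of F4 to 14 should give the propargylic alcohol F5. syn-Methylcupration of the ynol ether (MeMgBr, CuBr·SMe2, Et2O, −30 °C; copper on the oxygen-bearing carbon) gives the alkenylcopper bromomagnesium alkoxide F6, and protonolysis of F6 returns the route at 23 with the same (Z)-enol ether.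

3. Step 5. Conversion may be incomplete, oxidation may compete at the C7 methine, or the alcohol may over-oxidise unevenly. The fallback sets out from 6. Ene-type allylic chlorination (NaOCl, CeCl3·7H2O, CH2Cl2/H2O) should give the allylic chloride F7. Oxidation of F7 with 4-methylmorpholine N-oxide in MeCN (Kornblum type) should give the enal and return the route at 8, skipping step 6.

**Further compounds**
F1 | step 13 | trimethylsilyl ether of 23 | C=C[C@]1(C)[C@@H](O[Si](C)(C)C(C)(C)C)C[C@H]2[C@@H](C)C(=O)O[C@H]2[C@]1(O[Si](C)(C)C)/C(C)=C\OCc1ccc(OC)cc1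
F2 | step 13 | ring-expanded trimethylsilyl enol ether (silyl analogue of 26) | COc1ccc(CO[C@H]2C/C=C(/C)[C@@H](O[Si](C)(C)C(C)(C)C)C[C@@H]3[C@H](/C(O[Si](C)(C)C)=C/2C)OC(=O)[C@@H]3C)cc1
F3 | step 12 | 1-({[(E)-1,2-dichloroethenyl]oxy}methyl)-4-methoxybenzene | Cl/C=C(/Cl)OCc1ccc(OC)cc1
F4 | step 12 | lithium [(4-methoxybenzyl)oxy]acetylide | [Li]C#COCc1ccc(OC)cc1
F5 | step 12 | (3R,3aS,5S,6R,7R,7aR)-5-[(tert-butyldimethylsilyl)oxy]-6-ethenyl-7-hydroxy-7-{[(4-methoxyphenyl)methoxy]ethynyl}-3,6-dimethylhexahydro-1-benzofuran-2(3H)-one | C=C[C@]1(C)[C@@H](O[Si](C)(C)C(C)(C)C)C[C@H]2[C@@H](C)C(=O)O[C@H]2[C@]1(O)C#COCc1ccc(OC)cc1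
F6 | step 12 | alkenylcopper bromomagnesium alkoxide from syn-methylcupration of F5 | C=C[C@]1(C)[C@@H](O[Si](C)(C)C(C)(C)C)C[C@H]2[C@@H](C)C(=O)O[C@H]2[C@]1(O[Mg]Br)/C(C)=C(/[Cu])OCc1ccc(OC)cc1
F7 | step 5 | (2R,3S,5R)-3-[(tert-butyldimethylsilyl)oxy]-5-(3-chloroprop-1-en-2-yl)-2-ethenyl-2-methylcyclohexan-1-one | C=C[C@]1(C)[C@@H](O[Si](C)(C)C(C)(C)C)C[C@@H](C(=C)CCl)CC1=O
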